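Amounts first: the nucleophile is charged as its protonated form, and the free base is there to take acid off it and give the electrophile free nucleophile to react with.

electrophile 1.5 M; protonated nucleophile 1.80 M; time 8.0 h

* the concentration of free base at which the part of the electrophile that has reacted at 8.0 h is just 50%, in M

    electrophile + nucleophile → acid set free + target (k1 = 0.00247 M⁻¹ min⁻¹)
    nucleophile + acid set free ⇌ protonated nucleophile, settled at all times (K2 = 1400 M⁻¹)
    acid set free + free base ⇌ salt of the base, settled at all times (K3 = 1160 M⁻¹)
    free base ⇌ dormant form (K4 = 1.51, k4 = 0.00383 min⁻¹)
    nucleophile + target ⇌ idle adduct, settled at all times (K5 = 3.0 M⁻¹)
    electrophile + target → side product (k6 = 0.00881 M⁻¹ min⁻¹)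

Each turnover of electrophile with nucleophile uses up one nucleophile and sets one acid free, and that acid must go to the base or it protonates a second nucleophile. To hold the free nucleophile level, the base, acting as a buffer, pays two acids per turnover: that one, and the one that frees a replacement nucleophile. If the used electrophile all went this way, the bill would be

b = 1.50 M.

But does that much base free enough nucleophile? We take the acid steps as balanced. Free base and dormant form relax by their own step, both ways together, with a half-life of 1.81 h, shorter than the run of 8.0 h, so we count them as one pool. The handover number E, the balance constant for acid passing from protonated nucleophile to that whole pool, 0.330, is the salt constant over the protonation constant, divided by one plus the dormant constant. Setting turnover aside, with c the protonated nucleophile charged and n the nucleophile freed,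

n·n = E·(c − n)·(b − n), so n = 0.598 M.

Held at that level, with the electrophile as charged, step 1 would use the wanted part in 5.64 h, sooner than 8.0 h. That is the first objection: n is not held, since every turnover spends base, so a reserve is needed. The second objection pulls the other way. With the other concentrations as charged, free target has a half-life of 0.87 h by the side step alone, shorter than the 3.1 h of nucleophile by step 1 alone, so the side step takes part of the electrophile and frees no acid. If it kept pace with step 1, turnover would be 0.375 M, the bill 0.750 M, and the reserve 0.750 M. We stay at about 1.50 M.

The forecast says 2.2 M, between 1.8 M and 2.7 M, “counting the fast side reaction of target with electrophile”, which is more than our figure.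

The simulation gives 1.52 M.

A flask with 1.22 M of free base reacts 45.2% of its electrophile at 8.0 h. The handover number gives n = 0.603 M for the first flask and 0.535 M for this one, a ratio of 0.887, while the parts reacted stand in a ratio of 0.903.

The constants used here are assumed, and the outcome is calculated.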